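**Assumption:** the target is taken exactly as the given SMILES, i.e. methyl (1S,5E,8S,12S)-1-methyl-3,10,13-trioxo-8-(prop-1-en-2-yl)-15-oxabicyclo[10.2.1]pentadec-5-ene-5-carboxylate; the locants of this name are used below.

## Retrosynthetic overview

1. Target 28 ⇐ macrocyclic diol 27: the C-3 and C-13 carbinols are oxidised last, so the epimerisable C-12 and the β,γ-unsaturated C-3 ketone exist only at the end.
2. The 14-membered carbocycle ⇐ ring-closing metathesis at C5=C6 of seco-triene 25 (terminal alkene plus 2-substituted acrylate).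
3. 25 ⇐ keto aldehyde 22 + methyl 2-(bromomethyl)acrylate 23 (Barbier); 22 ⇐ dithiane 18 + iodide 10 (C10–C11 bond, Corey–Seebach).
4. Oxolane fragment 10 comes from acrolein: Sharpless kinetic resolution sets C-12, an oxocarbenium C-glycosylation sets the quaternary C-1. Fragment 18 comes from (S)-carvone and carries C-8.
5. Ring order: oxolane (step 5), then the 14-membered ring (step 16); the furanone carbonyl is unveiled in step 18.

## Route

### Oxolane fragment

**Step 1**
Reactants: 1 acrolein; 2 2-methylallylmagnesium chloride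
Product: 3 rac-5-methylhexa-1,5-dien-3-ol
Conditions: THF, −78 °C; sat. aq. NH4Cl
Reagents that add atoms: none
Why: Grignard 1,2-addition to the enal gives the racemic secondary allylic alcohol needed for the kinetic resolution; no stereocentre is controlled here.

**Step 2**
Reactants: 3 rac-5-methylhexa-1,5-dien-3-ol
Product: 4 (1R)-3-methyl-1-[(2S)-oxiran-2-yl]but-3-en-1-ol
Conditions: Ti(OiPr)4 (0.15 equiv), D-(−)-diisopropyl tartrate (0.18 equiv), t-BuOOH (0.45 equiv), 4 Å MS, CH2Cl2, −20 °C
Reagents that add atoms: tert-butyl hydroperoxide, CC(C)(C)OO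
Why: Sharpless kinetic resolution: with the D-tartrate the (R)-alcohol is epoxidised much faster than (S)-3 (left behind) and gives the erythro epoxy alcohol, which fixes the future C-12 (S) and the temporary C-13 carbinol (R); the isolated 1,1-disubstituted alkene is inert.

**Step 3**
Reactants: 4 (1R)-3-methyl-1-[(2S)-oxiran-2-yl]but-3-en-1-ol
Product: 5 (2S)-2-[(1R)-1-[(4-methoxybenzyl)oxy]-3-methylbut-3-en-1-yl]oxirane
Conditions: NaH, PMBBr, Bu4NI (cat.), THF, −20 → 0 °C
Reagents that add atoms: 4-methoxybenzyl bromide, COc1ccc(CBr)cc1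
Why: Williamson etherification with a reactive benzylic bromide at low temperature outruns Payne rearrangement and installs the alkoxy group that later steers step 6 and is removable with DDQ.

**Step 4**
Reactants: 5 (2S)-2-[(1R)-1-[(4-methoxybenzyl)oxy]-3-methylbut-3-en-1-yl]oxirane
Product: 6 (2R,3R)-1-iodo-3-[(4-methoxybenzyl)oxy]-5-methylhex-5-en-2-ol
Conditions: LiI, AcOH, THF, 0 °C → rt
Reagents that add atoms: lithium iodide, [Li+].[I-]
Why: SN2 opening of the terminal epoxide by iodide at the CH2 carbon (halohydrin formation) leaves the C–O bond at the stereocentre untouched (the descriptor changes only through CIP priorities) and is done before any ketone is present, so carbonyl participation cannot invert that centre.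

**Step 5**
Reactants: 6 (2R,3R)-1-iodo-3-[(4-methoxybenzyl)oxy]-5-methylhex-5-en-2-ol
Product: 8 (2R,3R,5RS)-2-(iodomethyl)-5-methoxy-3-[(4-methoxybenzyl)oxy]-5-methyloxolane, via hydroxy ketone 7 (not isolated)
Conditions: O3, CH2Cl2/MeOH (4:1), −78 °C (stopped at the alkene end-point); Me2S; then CSA (cat.), rt
Reagents that add atoms: ozone, [O-][O+]=O; methanol, CO
Why: ozonolysis of the only alkene gives the γ-hydroxy methyl ketone 7, which closes under acid in methanol to the five-membered cyclic methyl ketal (Fischer-type glycosidation); this forms the oxolane ring, and the anomeric mixture is irrelevant because C-5 is ionised in step 6.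

**Step 6**
Reactants: 8 (2R,3R,5RS)-2-(iodomethyl)-5-methoxy-3-[(4-methoxybenzyl)oxy]-5-methyloxolane
Product: 10 (2R,3R,5R)-5-(2,2-dimethoxyethyl)-2-(iodomethyl)-3-[(4-methoxybenzyl)oxy]-5-methyloxolane, via oxocarbenium ion 9 (not isolated)
Conditions: CH2=CHOMe (2 equiv), BF3·OEt2 (0.3 equiv), CH2Cl2, −78 °C; Et3N quench
Reagents that add atoms: methoxyethene, COC=C
Why: acetal–enol ether condensation (Mukaiyama-type C-glycosylation): the enol ether attacks the inside face of the envelope oxocarbenium ion whose 3-alkoxy group is pseudoaxial, so the new C–C bond is cis to OPMB and trans to CH2I, setting the quaternary future C-1; the returning methoxide closes the dimethyl acetal.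

### Carvone fragment

**Step 7**
Reactants: 11 (S)-(+)-carvone
Product: 12 (1S,4S,6S)-1-methyl-4-(prop-1-en-2-yl)-7-oxabicyclo[4.1.0]heptan-2-one
Conditions: 30% H2O2, NaOH (cat.), MeOH, 0 °C
Reagents that add atoms: hydrogen peroxide, OO
Why: Weitz–Scheffer nucleophilic epoxidation touches only the enone and not the isopropenyl group; the two new stereocentres (trans to isopropenyl) are destroyed in step 8.

**Step 8**
Reactants: 12 (1S,4S,6S)-1-methyl-4-(prop-1-en-2-yl)-7-oxabicyclo[4.1.0]heptan-2-one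
Product: 14 (3S)-5-oxo-3-(prop-1-en-2-yl)pentanoic acid, via dihydroxy ketone 13 (not isolated)
Conditions: H5IO6 (2.5 equiv), THF/H2O, 0 °C → rt
Reagents that add atoms: water, O
Why: acid opening of the epoxide to diol 13, then Malaprade cleavage of the glycol and α-ketol bonds, excises the methyl-bearing ring carbon as acetic acid and leaves a differentiated aldehyde and acid; the stereocentre is β to both carbonyls and cannot epimerise.

**Step 9**
Reactants: 14 (3S)-5-oxo-3-(prop-1-en-2-yl)pentanoic acid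
Product: 15 (3S)-3-(prop-1-en-2-yl)hex-5-enoic acid
Conditions: Ph3PCH3Br (2.2 equiv), KN(SiMe3)2 (2.2 equiv), THF, 0 °C → rt; aq. HCl
Reagents that add atoms: methyltriphenylphosphonium bromide, C[P+](c1ccccc1)(c1ccccc1)c1ccccc1.[Br-]
Why: Wittig methylenation of the aldehyde; the first equivalent of ylide is consumed by the acid, whose carboxylate is inert and is re-protonated on work-up.

**Step 10**
Reactants: 15 (3S)-3-(prop-1-en-2-yl)hex-5-enoic acid
Product: 16 (3S)-3-(prop-1-en-2-yl)hex-5-en-1-ol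
Conditions: LiAlH4, THF, 0 °C → rt; H2O work-up
Reagents that add atoms: none
Why: hydride reduction of the carboxylic acid to the primary alcohol; isolated alkenes are inert to LiAlH4.

**Step 11**
Reactants: 16 (3S)-3-(prop-1-en-2-yl)hex-5-en-1-ol
Product: 17 (3S)-3-(prop-1-en-2-yl)hex-5-enal
Conditions: Dess–Martin periodinane, CH2Cl2, 0 °C → rt
Reagents that add atoms: none
Why: Dess–Martin oxidation stops cleanly at the aldehyde under near-neutral conditions, and the β-stereocentre is not at risk.

**Step 12**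
Reactants: 17 (3S)-3-(prop-1-en-2-yl)hex-5-enal
Product: 18 2-[(2S)-2-(prop-1-en-2-yl)pent-4-en-1-yl]-1,3-dithiane
Conditions: HS(CH2)3SH, BF3·OEt2 (0.2 equiv), CH2Cl2, −40 → −20 °C
Reagents that add atoms: propane-1,3-dithiol, SCCCS
Why: Lewis-acid thioacetalisation converts the aldehyde carbon (future C-10) into an acyl-anion equivalent (Corey–Seebach umpolung); low temperature protects the isopropenyl group.

### Union and end-game

**Step 13**
Reactants: 18 2-[(2S)-2-(prop-1-en-2-yl)pent-4-en-1-yl]-1,3-dithiane; 10 (2R,3R,5R)-5-(2,2-dimethoxyethyl)-2-(iodomethyl)-3-[(4-methoxybenzyl)oxy]-5-methyloxolane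
Product: 20 2-{[(2S,3R,5R)-5-(2,2-dimethoxyethyl)-3-[(4-methoxybenzyl)oxy]-5-methyloxolan-2-yl]methyl}-2-[(2S)-2-(prop-1-en-2-yl)pent-4-en-1-yl]-1,3-dithiane, via lithiated dithiane 19 (not isolated)
Conditions: t-BuLi (1.05 equiv), THF/HMPA (9:1), −78 °C; then 10, −78 → −30 °C
Reagents that add atoms: none
Why: Corey–Seebach alkylation: the sulfur-stabilised carbanion displaces the primary iodide (SN2) and forms the C10–C11 bond; acetal, PMB ether and unactivated alkenes tolerate the anion, and no stereocentre is touched.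

**Step 14**
Reactants: 20 (the dithiane from step 13)
Product: 22 2-[(2R,4R,5S)-4-[(4-methoxybenzyl)oxy]-2-methyl-5-[(4S)-2-oxo-4-(prop-1-en-2-yl)hept-6-en-1-yl]oxolan-2-yl]acetaldehyde, via keto acetal 21 (not isolated)
Conditions: PhI(O2CCF3)2 (1.5 equiv), MeCN/H2O (9:1), 0 °C, 15 min; then rt, 2 h
Reagents that add atoms: water, O
Why: oxidative dithiane hydrolysis with the hypervalent iodine reagent is fast enough to spare alkenes and the PMB ether and gives ketone 21; the trifluoroacetic acid liberated then hydrolyses the dimethyl acetal, so both carbonyls are unmasked in one flask.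

**Step 15**
Reactants: 22 (the keto aldehyde from step 14); 23 methyl 2-(bromomethyl)acrylate
Product: 25 methyl (4RS)-4-hydroxy-5-[(2S,4R,5S)-4-[(4-methoxybenzyl)oxy]-2-methyl-5-[(4S)-2-oxo-4-(prop-1-en-2-yl)hept-6-en-1-yl]oxolan-2-yl]-2-methylidenepentanoate, via allylindium reagent 24 (not isolated)
Conditions: In powder, THF/H2O (1:1), rt
Reagents that add atoms: none
Why: indium-mediated Barbier allylation in water adds the 2-(methoxycarbonyl)allyl unit to the aldehyde only (the ketone is much slower) and stops at the hydroxy ester; the new carbinol (future C-3 ketone) is carried as an epimer mixture.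

**Step 16**
Reactants: 25 (the seco-triene from step 15)
Product: 26 methyl (1S,3RS,5E,8S,12S,13R)-3-hydroxy-13-[(4-methoxybenzyl)oxy]-1-methyl-10-oxo-8-(prop-1-en-2-yl)-15-oxabicyclo[10.2.1]pentadec-5-ene-5-carboxylate
Conditions: second-generation Hoveyda–Grubbs catalyst RuCl2(H2IMes)(=CH-C6H4-2-OiPr) (10 mol %), 1,4-benzoquinone (20 mol %), toluene (1 mM), 60 °C
Reagents that add atoms: none
Why: ring-closing metathesis between the terminal alkene and the 2-substituted acrylate closes the 14-membered carbocycle with loss of ethene; 2-substituted acrylates give the ester-trans (E) trisubstituted enoate, the ring accommodates the resulting cis ring olefin, and the isopropenyl group is too hindered to compete.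

**Step 17**
Reactants: 26 (the macrocyclic PMB ether from step 16)
Product: 27 methyl (1S,3RS,5E,8S,12S,13R)-3,13-dihydroxy-1-methyl-10-oxo-8-(prop-1-en-2-yl)-15-oxabicyclo[10.2.1]pentadec-5-ene-5-carboxylate
Conditions: DDQ (1.5 equiv), CH2Cl2/pH 7 buffer (10:1), 0 °C
Reagents that add atoms: none
Why: oxidative PMB ether cleavage by DDQ under buffered conditions leaves the enoate, the isopropenyl group and the β-alkoxy ketone untouched.

**Step 18**
Reactants: 27 (the macrocyclic diol from step 17)
Product: 28 methyl (1S,5E,8S,12S)-1-methyl-3,10,13-trioxo-8-(prop-1-en-2-yl)-15-oxabicyclo[10.2.1]pentadec-5-ene-5-carboxylate (CNP0163183.4)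
Conditions: Dess–Martin periodinane (4 equiv), NaHCO3, CH2Cl2, 0 °C → rt
Reagents that add atoms: none
Why: double Dess–Martin oxidation converts both carbinols to ketones under buffered, non-basic conditions, so C-12 (now α to a ketone), the β-alkoxy ketones and the β,γ-unsaturated ketone are not equilibrated; the C-3 epimers converge and the C-13 control element is erased.

## Compound list

1 | acrolein (prop-2-enal) | C=CC=O | starting material
2 | 2-methylallylmagnesium chloride | CC(=C)C[Mg]Cl | starting material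
3 | rac-5-methylhexa-1,5-dien-3-ol | C=CC(O)CC(C)=C | intermediate
4 | (1R)-3-methyl-1-[(2S)-oxiran-2-yl]but-3-en-1-ol | C=C(C)C[C@@H](O)[C@@H]1CO1 | intermediate
5 | (2S)-2-[(1R)-1-[(4-methoxybenzyl)oxy]-3-methylbut-3-en-1-yl]oxirane | C=C(C)C[C@@H](OCc1ccc(OC)cc1)[C@@H]1CO1 | intermediate
6 | (2R,3R)-1-iodo-3-[(4-methoxybenzyl)oxy]-5-methylhex-5-en-2-ol | C=C(C)C[C@@H](OCc1ccc(OC)cc1)[C@H](CI)O | intermediate
7 | (4R,5R)-5-hydroxy-6-iodo-4-[(4-methoxybenzyl)oxy]hexan-2-one (hydroxy ketone, in equilibrium with its cyclic hemiketal) | CC(=O)C[C@@H](OCc1ccc(OC)cc1)[C@H](CI)O | intermediate (not isolated)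
8 | (2R,3R,5RS)-2-(iodomethyl)-5-methoxy-3-[(4-methoxybenzyl)oxy]-5-methyloxolane | COC1(C)C[C@@H](OCc2ccc(OC)cc2)[C@H](CI)O1 | intermediate
9 | (2R,3R)-2-(iodomethyl)-3-[(4-methoxybenzyl)oxy]-5-methyl-3,4-dihydro-2H-furan-1-ium methoxytrifluoroborate (oxocarbenium ion) | CC1=[O+][C@@H](CI)[C@H](OCc2ccc(OC)cc2)C1.CO[B-](F)(F)F | intermediate (not isolated)
10 | (2R,3R,5R)-5-(2,2-dimethoxyethyl)-2-(iodomethyl)-3-[(4-methoxybenzyl)oxy]-5-methyloxolane | COC(OC)C[C@@]1(C)C[C@@H](OCc2ccc(OC)cc2)[C@H](CI)O1 | intermediate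
11 | (S)-(+)-carvone | CC1=CC[C@@H](CC1=O)C(C)=C | starting material
12 | (1S,4S,6S)-1-methyl-4-(prop-1-en-2-yl)-7-oxabicyclo[4.1.0]heptan-2-one | C[C@]12O[C@H]1C[C@@H](CC2=O)C(C)=C | intermediate
13 | (2S,3R,5S)-2,3-dihydroxy-2-methyl-5-(prop-1-en-2-yl)cyclohexan-1-one (dihydroxy ketone, shown for anti opening) | C[C@]1(O)[C@H](O)C[C@@H](CC1=O)C(C)=C | intermediate (not isolated)
14 | (3S)-5-oxo-3-(prop-1-en-2-yl)pentanoic acid | C=C(C)[C@H](CC(=O)O)CC=O | intermediate
15 | (3S)-3-(prop-1-en-2-yl)hex-5-enoic acid | C=C(C)[C@H](CC(=O)O)CC=C | intermediate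
16 | (3S)-3-(prop-1-en-2-yl)hex-5-en-1-ol | C=C(C)[C@H](CCO)CC=C | intermediate
17 | (3S)-3-(prop-1-en-2-yl)hex-5-enal | C=C(C)[C@H](CC=O)CC=C | intermediate
18 | 2-[(2S)-2-(prop-1-en-2-yl)pent-4-en-1-yl]-1,3-dithiane | C=C(C)[C@H](CC1SCCCS1)CC=C | intermediate
19 | 2-lithio-2-[(2S)-2-(prop-1-en-2-yl)pent-4-en-1-yl]-1,3-dithiane (lithiated dithiane) | C=C(C)[C@H](CC1([Li])SCCCS1)CC=C | intermediate (not isolated)
20 | 2-{[(2S,3R,5R)-5-(2,2-dimethoxyethyl)-3-[(4-methoxybenzyl)oxy]-5-methyloxolan-2-yl]methyl}-2-[(2S)-2-(prop-1-en-2-yl)pent-4-en-1-yl]-1,3-dithiane | COC(OC)C[C@@]1(C)C[C@@H](OCc2ccc(OC)cc2)[C@H](CC3(C[C@H](CC=C)C(C)=C)SCCCS3)O1 | intermediate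
21 | (4S)-1-[(2S,3R,5R)-5-(2,2-dimethoxyethyl)-3-[(4-methoxybenzyl)oxy]-5-methyloxolan-2-yl]-4-(prop-1-en-2-yl)hept-6-en-2-one (keto acetal) | COC(OC)C[C@@]1(C)C[C@@H](OCc2ccc(OC)cc2)[C@H](CC(=O)C[C@H](CC=C)C(C)=C)O1 | intermediate (not isolated)
22 | 2-[(2R,4R,5S)-4-[(4-methoxybenzyl)oxy]-2-methyl-5-[(4S)-2-oxo-4-(prop-1-en-2-yl)hept-6-en-1-yl]oxolan-2-yl]acetaldehyde | O=CC[C@@]1(C)C[C@@H](OCc2ccc(OC)cc2)[C@H](CC(=O)C[C@H](CC=C)C(C)=C)O1 | intermediate
23 | methyl 2-(bromomethyl)acrylate | COC(=O)C(=C)CBr | starting material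
24 | [2-(methoxycarbonyl)prop-2-en-1-yl]indium dibromide (allylindium reagent, written as the RInBr2 component of the sesquibromide) | COC(=O)C(=C)C[In](Br)Br | intermediate (not isolated)
25 | methyl (4RS)-4-hydroxy-5-[(2S,4R,5S)-4-[(4-methoxybenzyl)oxy]-2-methyl-5-[(4S)-2-oxo-4-(prop-1-en-2-yl)hept-6-en-1-yl]oxolan-2-yl]-2-methylidenepentanoate | COC(=O)C(=C)CC(O)C[C@@]1(C)C[C@@H](OCc2ccc(OC)cc2)[C@H](CC(=O)C[C@H](CC=C)C(C)=C)O1 | intermediate
26 | methyl (1S,3RS,5E,8S,12S,13R)-3-hydroxy-13-[(4-methoxybenzyl)oxy]-1-methyl-10-oxo-8-(prop-1-en-2-yl)-15-oxabicyclo[10.2.1]pentadec-5-ene-5-carboxylate | C=C(C)[C@H]1C/C=C(/C(=O)OC)CC(O)C[C@@]2(C)C[C@@H](OCc3ccc(OC)cc3)[C@H](CC(=O)C1)O2 | intermediate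
27 | methyl (1S,3RS,5E,8S,12S,13R)-3,13-dihydroxy-1-methyl-10-oxo-8-(prop-1-en-2-yl)-15-oxabicyclo[10.2.1]pentadec-5-ene-5-carboxylate | C=C(C)[C@H]1C/C=C(/C(=O)OC)CC(O)C[C@@]2(C)C[C@@H](O)[C@H](CC(=O)C1)O2 | intermediate
28 | methyl (1S,5E,8S,12S)-1-methyl-3,10,13-trioxo-8-(prop-1-en-2-yl)-15-oxabicyclo[10.2.1]pentadec-5-ene-5-carboxylate (CNP0163183.4) | C=C(C)[C@H]1C/C=C(/C(=O)OC)CC(=O)C[C@@]2(C)CC(=O)[C@H](CC(=O)C1)O2 | target

## Step count and risks

Total step count: 18.
Longest linear sequence: 12 steps (steps 1–6 then 13–18; the carvone branch 7–12 then 13–18 is equally long).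

**Three steps most likely to fail**

Step 13. The hindered 2-substituted lithiodithiane 19 must displace a primary iodide that is β-branched and β-oxygenated; E2 elimination to the exocyclic enol ether and slow SN2 are the dangers. The fallback sets out from acid 15 and iodide 10 and avoids a carbanion altogether. Acid 15 is converted with oxalyl chloride and catalytic DMF in CH2Cl2 into (3S)-3-(prop-1-en-2-yl)hex-5-enoyl chloride F3. F3 is joined to 10 by a nickel-catalysed reductive cross-electrophile coupling (NiCl2·DME 10 mol %, 4,4'-di-tert-butyl-2,2'-bipyridine, Mn powder, DMA, 0 °C → rt), which forms the ketone through an alkyl radical and an acyl-nickel species. This gives keto acetal 21 directly; the fallback comes back to the route at 21, which is hydrolysed to 22 with dilute CF3CO2H in MeCN/H2O as in the second stage of step 14.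

Step 16. The ring closure has to form a trisubstituted enoate in a 14-membered ring; the E/Z outcome is not certain, and oligomers or slow lactonisation of the γ-hydroxy ester can intrude. The fallback sets out from 25 and accepts whatever geometry the metathesis gives. If the ring closes mainly to methyl (1S,3RS,5Z,8S,12S,13R)-3-hydroxy-13-[(4-methoxybenzyl)oxy]-1-methyl-10-oxo-8-(prop-1-en-2-yl)-15-oxabicyclo[10.2.1]pentadec-5-ene-5-carboxylate F4, this isomer is not discarded. It is equilibrated by reversible thiyl-radical addition–elimination (PhSSPh catalytic, hν, benzene, rt), a neutral method that spares the β-alkoxy ketone, towards the ester-trans enoate. The fallback comes back to the route at 26.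

Step 6. The acetal–enol ether condensation can telomerise (the product acetal can ionise again), and the facial selectivity at a methyl-substituted oxocarbenium ion is predicted, not proven. The fallback sets out from 8 and uses a nucleophile that cannot add twice and whose diastereomer ratio can be read directly. Hosomi–Sakurai allylation of 8 (allyltrimethylsilane, BF3·OEt2, CH2Cl2, −78 °C; same inside-attack model) gives (2R,3R,5S)-2-(iodomethyl)-3-[(4-methoxybenzyl)oxy]-5-methyl-5-(prop-2-en-1-yl)oxolane F1, from which any minor epimer is removed. Lemieux–Johnson cleavage (OsO4 catalytic, NaIO4, 2,6-lutidine, dioxane/H2O) then gives 2-[(2R,4R,5R)-5-(iodomethyl)-4-[(4-methoxybenzyl)oxy]-2-methyloxolan-2-yl]acetaldehyde F2. Acetalisation (MeOH, PPTS, 4 Å MS) converts F2 into 10, where the fallback comes back to the route.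

## Further compounds

F1 | step 6 | (2R,3R,5S)-2-(iodomethyl)-3-[(4-methoxybenzyl)oxy]-5-methyl-5-(prop-2-en-1-yl)oxolane | C=CC[C@@]1(C)C[C@@H](OCc2ccc(OC)cc2)[C@H](CI)O1
F2 | step 6 | 2-[(2R,4R,5R)-5-(iodomethyl)-4-[(4-methoxybenzyl)oxy]-2-methyloxolan-2-yl]acetaldehyde | O=CC[C@@]1(C)C[C@@H](OCc2ccc(OC)cc2)[C@H](CI)O1
F3 | step 13 | (3S)-3-(prop-1-en-2-yl)hex-5-enoyl chloride | C=C(C)[C@H](CC(=O)Cl)CC=C
F4 | step 16 | methyl (1S,3RS,5Z,8S,12S,13R)-3-hydroxy-13-[(4-methoxybenzyl)oxy]-1-methyl-10-oxo-8-(prop-1-en-2-yl)-15-oxabicyclo[10.2.1]pentadec-5-ene-5-carboxylate | C=C(C)[C@H]1C/C=C(\C(=O)OC)CC(O)C[C@@]2(C)C[C@@H](OCc3ccc(OC)cc3)[C@H](CC(=O)C1)O2
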